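**Retrosynthetic overview**
1. Feature: in ring A the tertiary carbinol C1' and the ketone C4' lie 1,4 to each other across C2'=C3', and C1' adjoins the quaternary C6' (CH3 and C8'H2O-acyl). This O–C1'–C2'=C3'–C4'–O array is what a 1',4'-epidioxide of a C1'=C2'–C3'=C4' cyclohexadiene leaves behind, so both oxygens are taken from O2.
2. Target ⇒ (fluoride) bis[2-(trimethylsilyl)ethyl] (TMSE) ester ⇒ (Kornblum–DeLaMare opening, singlet-oxygen [4+2]) a tetraene that already carries the HMG ester and the (2Z,4E)-dienoate.
3. Tetraene ⇒ the O8'–acyl bond (Steglich) to an enantiopure HMG half ester, and the C1'–C5 bond (Stille) between a ring dienyl triflate and a stannyl dienoate from but-2-ynoic acid. The half ester is made from (R)-mevalonolactone, because mono-esterifying the prochiral diacid would give a racemate.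
4. Dienyl triflate ⇒ 2,6-dimethylcyclohex-2-enone + formaldehyde. Catalytic asymmetric hydroxymethylation sets C6', which later steers O2 at C1'.
5. Rings: ring A is bought. The only ring closed is the transient 1,2-dioxane of the epidioxide, which is opened again in the same flask.

Key step: step 15

Numbering: ring C1'–C6' and side chain C1–C5 as in abscisic acid; C8' is the oxygenated carbon on C6'. CIP descriptors at C6' and at the HMG carbinol change along the route only because substituent ranks change.

Assumption: the sense of induction of the scandium–bipyridine catalyst on this dienol silane is inferred from related α-methyl cyclic silicon enolates. Both ligand antipodes are available, and the one that leads to the (6S)-alcohol, written here as (R,R), is used.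

**Step 1**
Reactants: 1 2,6-dimethylcyclohex-2-en-1-one (racemic)
Product: 3 [(2,6-dimethylcyclohexa-1,5-dien-1-yl)oxy]trimethylsilane, via lithium dienolate 2 (not isolated)
Conditions: LDA, THF, −78 °C; TMSCl, −78 → 0 °C
Reagents that add atoms: chlorotrimethylsilane, C[Si](C)(C)Cl
Why: Kinetic α'-deprotonation of the enone followed by O-silylation (silyl enol ether formation) removes the C6–H, erases the racemic centre and fixes C6 as the nucleophilic carbon.

**Step 2**
Reactants: 3 [(2,6-dimethylcyclohexa-1,5-dien-1-yl)oxy]trimethylsilane; 4 formaldehyde (aqueous solution)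
Product: 5 (6S)-6-(hydroxymethyl)-2,6-dimethylcyclohex-2-en-1-one
Conditions: aq. HCHO, Sc(OTf)3 (10 mol %), (R,R)-6,6'-bis(1-hydroxy-2,2-dimethylpropyl)-2,2'-bipyridine (12 mol %), DME–H2O, −20 °C
Reagents that add atoms: none
Why: In this catalytic asymmetric Mukaiyama aldol hydroxymethylation of a silicon enolate, the chiral scandium–bipyridine complex binds formaldehyde and exposes one of its approaches to the tetrasubstituted enol silane, so that the C6–C8' bond forms on one face and sets the quaternary centre as S (catalyst control).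

**Step 3**
Reactants: 5 (6S)-6-(hydroxymethyl)-2,6-dimethylcyclohex-2-en-1-one
Product: 6 (6S)-6-{[(tert-butyldimethylsilyl)oxy]methyl}-2,6-dimethylcyclohex-2-en-1-one
Conditions: TBSCl, imidazole, DMF, rt
Reagents that add atoms: tert-butyldimethylsilyl chloride, CC(C)(C)[Si](C)(C)Cl
Why: Imidazole-promoted silyl ether formation on the primary alcohol masks the β-hydroxy ketone against retro-aldol loss of formaldehyde under the strong base of the next step and does not touch C6'.

**Step 4**
Reactants: 6 (6S)-6-{[(tert-butyldimethylsilyl)oxy]methyl}-2,6-dimethylcyclohex-2-en-1-one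
Product: 8 (6S)-6-{[(tert-butyldimethylsilyl)oxy]methyl}-2,6-dimethylcyclohexa-1,3-dien-1-yl trifluoromethanesulfonate, via lithium extended dienolate 7 (not isolated)
Conditions: LDA, THF, −78 °C; PhNTf2, −78 → 0 °C
Reagents that add atoms: N-phenylbis(trifluoromethanesulfonimide), O=S(=O)(N(c1ccccc1)S(=O)(=O)C(F)(F)F)C(F)(F)F
Why: With C6' quaternary the only acidic hydrogens are at γ-C4', so deprotonation gives the linear dienolate and O-sulfonylation (enol triflate formation) gives the C1'=C2'–C3'=C4' dienyl triflate, while silyloxide cannot be eliminated because no carbanion can form at C6'.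

**Step 5**
Reactants: 9 but-2-ynoic acid
Product: 10 (2Z)-3-iodobut-2-enoic acid
Conditions: NaI, AcOH, 115 °C
Reagents that add atoms: sodium iodide, [Na+].[I-]
Why: In this conjugate hydroiodination of an ynoic acid, iodide adds at C3 and protonation follows anti, which places I and CO2H cis and thereby fixes the future 2Z geometry.

**Step 6**
Reactants: 10 (2Z)-3-iodobut-2-enoic acid
Product: 11 2-(trimethylsilyl)ethyl (2Z)-3-iodobut-2-enoate
Conditions: Me3SiCH2CH2OH, DCC, DMAP (cat.), CH2Cl2, 0 °C → rt
Reagents that add atoms: 2-(trimethylsilyl)ethanol, C[Si](C)(C)CCO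
Why: Steglich esterification under near-neutral conditions keeps the Z-iodoalkene intact and installs a fluoride-labile ester that tolerates both palladium couplings.

**Step 7**
Reactants: 11 2-(trimethylsilyl)ethyl (2Z)-3-iodobut-2-enoate; 12 (E)-1,2-bis(tributylstannyl)ethene (excess)
Product: 13 2-(trimethylsilyl)ethyl (2Z,4E)-3-methyl-5-(tributylstannyl)penta-2,4-dienoate
Conditions: PdCl2(MeCN)2 (5 mol %), DMF, rt, dark
Reagents that add atoms: none
Why: Stille coupling of a vinyl iodide proceeds with retention at both sp2 carbons, and the excess of the symmetrical distannane holds the reaction at the mono-coupling stage, so the 2Z,4E stannyl dienoate should result.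

**Step 8**
Reactants: 8 dienyl triflate; 13 stannyl dienoate
Product: 14 2-(trimethylsilyl)ethyl (2Z,4E)-5-[(6R)-6-{[(tert-butyldimethylsilyl)oxy]methyl}-2,6-dimethylcyclohexa-1,3-dien-1-yl]-3-methylpenta-2,4-dienoate (same spatial arrangement at C6' as in 8)
Conditions: Pd2(dba)3 (5 mol %), AsPh3 (40 mol %), LiCl, NMP, 50 °C, degassed, dark
Reagents that add atoms: none
Why: This Stille coupling of an alkenyl triflate with an alkenylstannane forms C1'–C5 with retention of all alkene geometries, and the weakly bound arsine ligand in a polar solvent speeds up transmetalation at the congested carbon, a combination established for 2,6,6-trimethylcyclohexenyl triflates.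

**Step 9**
Reactants: 14 silyl-protected tetraene
Product: 15 2-(trimethylsilyl)ethyl (2Z,4E)-5-[(6R)-6-(hydroxymethyl)-2,6-dimethylcyclohexa-1,3-dien-1-yl]-3-methylpenta-2,4-dienoate
Conditions: HF·pyridine, pyridine, THF, 0 °C → rt
Reagents that add atoms: none
Why: Pyridine-buffered HF cleaves the primary silyl ether (acidic fluoride desilylation), whereas a 2-(trimethylsilyl)ethyl ester needs basic unsolvated fluoride to fragment, so the ester and the polyene should survive.

**Step 10**
Reactants: 16 (R)-mevalonolactone
Product: 18 benzyl (3R)-3,5-dihydroxy-3-methylpentanoate, via potassium mevalonate 17 (not isolated)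
Conditions: KOH (1 equiv), MeOH–H2O, rt, evaporate; BnBr, DMF, rt
Reagents that add atoms: potassium hydroxide, [K+].[OH-]; benzyl bromide, BrCc1ccccc1
Why: Lactone saponification followed by SN2 O-alkylation of the carboxylate tells the two arms of the skeleton apart without touching the tertiary carbinol centre, which is taken from the chiral pool.

**Step 11**
Reactants: 18 benzyl (3R)-3,5-dihydroxy-3-methylpentanoate
Product: 19 (3R)-5-(benzyloxy)-3-hydroxy-3-methyl-5-oxopentanoic acid
Conditions: TEMPO (cat.), PhI(OAc)2, MeCN–H2O, rt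
Reagents that add atoms: water, O
Why: The oxoammonium-mediated oxidation takes only the primary alcohol through the aldehyde hydrate to the acid, the tertiary alcohol cannot be oxidised, and the centre stays stereogenic because its two arms remain different (acid and benzyl ester).

**Step 12**
Reactants: 19 (3R)-5-(benzyloxy)-3-hydroxy-3-methyl-5-oxopentanoic acid
Product: 20 1-benzyl 5-[2-(trimethylsilyl)ethyl] (3S)-3-hydroxy-3-methylpentanedioate
Conditions: Me3SiCH2CH2OH, DCC, DMAP (cat.), CH2Cl2, 0 °C → rt
Reagents that add atoms: 2-(trimethylsilyl)ethanol, C[Si](C)(C)CCO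
Why: Steglich esterification of the free arm proceeds with the hindered tertiary hydroxyl as a spectator and cannot pass through the symmetrical anhydride, so the centre is not scrambled.

**Step 13**
Reactants: 20 mixed benzyl TMSE diester
Product: 21 (3S)-3-hydroxy-3-methyl-5-oxo-5-[2-(trimethylsilyl)ethoxy]pentanoic acid
Conditions: H2 (1 atm), Pd/C, EtOAc, rt
Reagents that add atoms: none
Why: Catalytic hydrogenolysis removes only the benzyl ester, since the molecule holds no alkene and the silylethyl ester is inert to hydrogen.

**Step 14**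
Reactants: 15 tetraene alcohol; 21 HMG half ester
Product: 22 ring-diene tetraene, the 8'-O-{(3S)-3-hydroxy-3-methyl-5-oxo-5-[2-(trimethylsilyl)ethoxy]pentanoyl} derivative of 15 (6'R)
Conditions: DCC, DMAP, CH2Cl2, 0 °C → rt, dark
Reagents that add atoms: none
Why: Steglich esterification acylates the neopentyl-type primary alcohol, while the tertiary hydroxyl of 21 is too hindered to compete and neither stereocentre lies at a reacting atom.

**Step 15**
Reactants: 22 ring-diene tetraene
Product: 24 bis[2-(trimethylsilyl)ethyl] ester of the target (1'R,6'S; HMG C3 S by CIP), via 1',4'-epidioxide 23 (not isolated)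
Conditions: O2, 5,10,15,20-tetraphenylporphyrin (1 mol %), CH2Cl2, −30 °C, visible light (>500 nm); then Ar purge, Et3N, −30 → 0 °C
Reagents that add atoms: dioxygen, O=O
Why: Sensitised singlet oxygen adds in a concerted suprafacial [4+2] cycloaddition to C1' and C4' of the ring diene, the only diene unit of 22 that is held s-cis, and so closes the six-membered 1,2-dioxane ring of the 2,3-dioxabicyclo[2.2.2]oct-5-ene 23 with both C–O bonds made in one event, the reaction type known from α-terpinene (ascaridole) and from 1-alkenyl-2,6,6-trimethylcyclohexa-1,3-dienes. Et3N then removes the only hydrogen on a peroxide-bearing carbon, C4'–H, and the O–O bond breaks (Kornblum–DeLaMare rearrangement), so the ketone can arise only at C4' and the tertiary alcohol only at C1', with C2'=C3' already in place and the peroxide ring opened again. C1' is controlled by C6': allylic 1,2-strain with the C1' side chain pushes the larger acyloxymethyl arm into the pseudoaxial position, where it covers its own face and its ester oxygens repel the incoming oxygen, so addition should occur on the face of the C6' methyl group and place the 1'-OH cis to that methyl; the C4' centre of 23 is set by the same event and is lost on opening. Chemoselectivity is needed against the twisted C2'=C1'–C5=C4 diene, the electron-poor dienoate and ene reaction at the allylic methyl groups, and the planar, electron-rich cyclohexadiene should outrun all of these. Low temperature, long-wavelength light and an oxygen-saturated solution hold back sensitised 2Z to 2E isomerisation, and the acylated O8' cannot add to the new enone.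

**Step 16**
Reactants: 24 bis[2-(trimethylsilyl)ethyl] ester
Product: 25 target CNP0183058.1 (1'R,6'S; HMG C3 R)
Conditions: Bu4NF, AcOH (buffer), THF, 0 °C → rt; work-up at pH 3
Reagents that add atoms: none
Why: Fluoride attack at silicon triggers β-fragmentation of both 2-(trimethylsilyl)ethyl esters to carboxylate, ethene and Me3SiF, and the acetic acid buffer keeps the medium mild enough to spare the C8' ester, both tertiary alcohols and the 2Z bond.

**Compound list**
1 | 2,6-dimethylcyclohex-2-en-1-one (racemic) | CC1CCC=C(C)C1=O | starting material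
2 | lithium 2,6-dimethylcyclohexa-1,5-dien-1-olate | [Li+].[O-]C1=C(C)CCC=C1C | intermediate
3 | [(2,6-dimethylcyclohexa-1,5-dien-1-yl)oxy]trimethylsilane | CC1=C(O[Si](C)(C)C)C(C)=CCC1 | intermediate
4 | formaldehyde | C=O | starting material
5 | (6S)-6-(hydroxymethyl)-2,6-dimethylcyclohex-2-en-1-one | CC1=CCC[C@@](C)(CO)C1=O | intermediate
6 | (6S)-6-{[(tert-butyldimethylsilyl)oxy]methyl}-2,6-dimethylcyclohex-2-en-1-one | CC1=CCC[C@@](C)(CO[Si](C)(C)C(C)(C)C)C1=O | intermediate
7 | lithium (6S)-6-{[(tert-butyldimethylsilyl)oxy]methyl}-2,6-dimethylcyclohexa-1,3-dien-1-olate | [Li+].CC1=C([O-])[C@](C)(CO[Si](C)(C)C(C)(C)C)CC=C1 | intermediate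
8 | (6S)-6-{[(tert-butyldimethylsilyl)oxy]methyl}-2,6-dimethylcyclohexa-1,3-dien-1-yl trifluoromethanesulfonate | CC1=C(OS(=O)(=O)C(F)(F)F)[C@](C)(CO[Si](C)(C)C(C)(C)C)CC=C1 | intermediate
9 | but-2-ynoic acid | CC#CC(=O)O | starting material
10 | (2Z)-3-iodobut-2-enoic acid | C/C(I)=C/C(=O)O | intermediate
11 | 2-(trimethylsilyl)ethyl (2Z)-3-iodobut-2-enoate | C/C(I)=C/C(=O)OCC[Si](C)(C)C | intermediate
12 | (E)-1,2-bis(tributylstannyl)ethene | CCCC[Sn](CCCC)(CCCC)/C=C/[Sn](CCCC)(CCCC)CCCC | starting material
13 | 2-(trimethylsilyl)ethyl (2Z,4E)-3-methyl-5-(tributylstannyl)penta-2,4-dienoate | CCCC[Sn](CCCC)(CCCC)/C=C/C(C)=C\C(=O)OCC[Si](C)(C)C | intermediate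
14 | 2-(trimethylsilyl)ethyl (2Z,4E)-5-[(6R)-6-{[(tert-butyldimethylsilyl)oxy]methyl}-2,6-dimethylcyclohexa-1,3-dien-1-yl]-3-methylpenta-2,4-dienoate | CC1=C(/C=C/C(C)=C\C(=O)OCC[Si](C)(C)C)[C@](C)(CO[Si](C)(C)C(C)(C)C)CC=C1 | intermediate
15 | 2-(trimethylsilyl)ethyl (2Z,4E)-5-[(6R)-6-(hydroxymethyl)-2,6-dimethylcyclohexa-1,3-dien-1-yl]-3-methylpenta-2,4-dienoate | CC1=C(/C=C/C(C)=C\C(=O)OCC[Si](C)(C)C)[C@](C)(CO)CC=C1 | intermediate
16 | (R)-mevalonolactone, (4R)-4-hydroxy-4-methyloxan-2-one | C[C@@]1(O)CCOC(=O)C1 | starting material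
17 | potassium (3R)-3,5-dihydroxy-3-methylpentanoate | [K+].C[C@@](O)(CCO)CC(=O)[O-] | intermediate
18 | benzyl (3R)-3,5-dihydroxy-3-methylpentanoate | C[C@@](O)(CCO)CC(=O)OCc1ccccc1 | intermediate
19 | (3R)-5-(benzyloxy)-3-hydroxy-3-methyl-5-oxopentanoic acid | C[C@@](O)(CC(=O)O)CC(=O)OCc1ccccc1 | intermediate
20 | 1-benzyl 5-[2-(trimethylsilyl)ethyl] (3S)-3-hydroxy-3-methylpentanedioate | C[C@@](O)(CC(=O)OCC[Si](C)(C)C)CC(=O)OCc1ccccc1 | intermediate
21 | (3S)-3-hydroxy-3-methyl-5-oxo-5-[2-(trimethylsilyl)ethoxy]pentanoic acid | C[C@@](O)(CC(=O)OCC[Si](C)(C)C)CC(=O)O | intermediate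
22 | ring-diene tetraene, 8'-O-(TMSE-HMG) ester of 15 (6'R, HMG C3 S) | CC1=C(/C=C/C(C)=C\C(=O)OCC[Si](C)(C)C)[C@](C)(COC(=O)C[C@](C)(O)CC(=O)OCC[Si](C)(C)C)CC=C1 | intermediate
23 | (1'R,4'R,6'S)-1',4'-epidioxide of 22, O–O bridge on the face of the C6' methyl group | CC1=C[C@H]2C[C@@](C)(COC(=O)C[C@](C)(O)CC(=O)OCC[Si](C)(C)C)[C@@]1(OO2)/C=C/C(C)=C\C(=O)OCC[Si](C)(C)C | intermediate
24 | bis[2-(trimethylsilyl)ethyl] ester of the target (1'R,6'S) | CC1=CC(=O)C[C@@](C)(COC(=O)C[C@](C)(O)CC(=O)OCC[Si](C)(C)C)[C@@]1(O)/C=C/C(C)=C\C(=O)OCC[Si](C)(C)C | intermediate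
25 | CNP0183058.1 (1'R,6'S,2Z,4E) | CC1=CC(=O)C[C@@](C)(COC(=O)C[C@](C)(O)CC(=O)O)[C@@]1(O)/C=C/C(C)=C\C(=O)O | target

**Step count**
Total step count: 16.
Longest linear sequence: 9 steps (steps 1–4, 8, 9, 14–16).

**Steps most likely to fail**

1. **Step 15.** Oxygen may add to both faces of the ring diene with little preference. It may also be diverted to [4+2] addition across C2'=C1'–C5=C4 or to ene reaction at the allylic methyl groups, and the sensitiser may isomerise the 2Z bond.
   - The fallback sets out from 14 and comes back at 23. The cycloaddition is moved ahead of the acylation, so that the bulkier silyloxymethyl arm decides the face and the peroxide serves as a masked enone.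
   - 14 is photooxygenated as in step 15 but without amine, and the silyl-protected 1',4'-epidioxide F1 is purified cold.
   - HF·pyridine/pyridine in THF then frees the hydroxy epidioxide F2, in which no enone is yet present for the alcohol to add to.
   - Steglich acylation with 21 (DCC, catalytic DMAP, −10 °C) gives 23, this time isolated, and Et3N opens it to 24. Opening of the peroxide after acylation is harmless, since it leads to 24 as well.

2. **Step 8.** Transmetalation at the palladium centre bound to the congested C1' may be slow. Triflate reduction, stannane homocoupling and 2Z to 2E isomerisation would then take over on prolonged heating.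
   - The fallback sets out from 8 and comes back at 14. The hindered C1'–C5 bond is made with a slim alkyne, and the alkene–alkene coupling is moved to the unhindered C4–C3 bond with reversed polarity.
   - Sonogashira coupling of 8 with ethynyltrimethylsilane (PdCl2(PPh3)2, CuI, Et3N, DMF) gives the silylated ring dienyne F3.
   - K2CO3 in MeOH gives the terminal dienyne F4.
   - Palladium-catalysed hydrostannation (Bu3SnH, PdCl2(PPh3)2, THF, 0 °C) places tin at the distal carbon and gives the (E)-vinylstannane F5.
   - Stille coupling of F5 with iodide 11 (PdCl2(MeCN)2, DMF, rt) gives 14.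

3. **Step 2.** Facial discrimination by the catalyst on this dienol silane may be insufficient, or the silyl enol ether may hydrolyse before the C–C bond forms.
   - The fallback sets out from 3 and comes back at 5. Catalyst control is replaced by resolution through covalent diastereomers.
   - Achiral Lewis-acid hydroxymethylation (aq. HCHO, Yb(OTf)3, THF–H2O) gives the racemic hydroxymethyl ketone F6.
   - Steglich esterification with (S)-O-methylmandelic acid gives the (6S) ester F7 and the (6R) ester F8, which are separated by chromatography or crystallisation.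
   - Brief methanolysis of F7 (K2CO3, MeOH, 0 °C) returns 5.

**Further compounds**
F1 | step 15 | 1',4'-epidioxide of 14 (1'R,4'R,6'S; O–O bridge anti to CH2OTBS) | CC1=C[C@H]2C[C@@](C)(CO[Si](C)(C)C(C)(C)C)[C@@]1(OO2)/C=C/C(C)=C\C(=O)OCC[Si](C)(C)C
F2 | step 15 | 8'-hydroxy 1',4'-epidioxide | CC1=C[C@H]2C[C@@](C)(CO)[C@@]1(OO2)/C=C/C(C)=C\C(=O)OCC[Si](C)(C)C
F3 | step 8 | tert-butyl({(1R)-1,3-dimethyl-2-[(trimethylsilyl)ethynyl]cyclohexa-2,4-dien-1-yl}methoxy)dimethylsilane | CC1=C(C#C[Si](C)(C)C)[C@](C)(CO[Si](C)(C)C(C)(C)C)CC=C1
F4 | step 8 | tert-butyl{[(1R)-2-ethynyl-1,3-dimethylcyclohexa-2,4-dien-1-yl]methoxy}dimethylsilane | CC1=C(C#C)[C@](C)(CO[Si](C)(C)C(C)(C)C)CC=C1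
F5 | step 8 | (E)-2-(ring dienyl)vinyl tributylstannane, TBS ether | CC1=C(/C=C/[Sn](CCCC)(CCCC)CCCC)[C@](C)(CO[Si](C)(C)C(C)(C)C)CC=C1
F6 | step 2 | racemic 6-(hydroxymethyl)-2,6-dimethylcyclohex-2-en-1-one | CC1=CCCC(C)(CO)C1=O
F7 | step 2 | [(1S)-1,3-dimethyl-2-oxocyclohex-3-en-1-yl]methyl (2S)-methoxy(phenyl)acetate | CC1=CCC[C@@](C)(COC(=O)[C@@H](OC)c2ccccc2)C1=O
F8 | step 2 | [(1R)-1,3-dimethyl-2-oxocyclohex-3-en-1-yl]methyl (2S)-methoxy(phenyl)acetate | CC1=CCC[C@](C)(COC(=O)[C@@H](OC)c2ccccc2)C1=O
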